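**Retrosynthetic overview**
- Last step: the target is a C6–C8''-linked biflavone (unit 1: 5,7-dihydroxy-4'-methoxyflavone; unit 2: 5-hydroxy-7,4'-dimethoxyflavone). It comes from its 5,5''-di-O-methyl 7-O-isopropyl ether by chelation-directed ether cleavage.
- Key disconnection: the strategy rests on the benzo ring of unit 1 (C4a, C5, C6, C7, C8, C8a), whose C6 carries the unit 2 aryl group between the oxygens on C5 and C7. It is cut at C4a–C5 and C6–C7 into a 6-alkoxy-2-pyranone ring fused to the 4-pyranone ring (giving C4a, C8a, C8, C7; its lactone C5/O6 leaves as CO2) and the two alkyne carbons of an 8-(methoxyethynyl)flavone (C5 with OMe, C6 with the aryl group).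
- Diene: the 4-pyranone ring is made first (alkynoyl chloride plus di-tert-butyl 3-oxoglutarate), then the 2-pyranone ring (cyclic anhydride, isopropyl half ester, enol lactonization).
- Dienophile: C8 iodination of 5,7,4'-trimethoxyflavone, then Negishi coupling with methoxyethynylzinc chloride.
- Ring order: 4-pyranone of unit 1, the sacrificial 2-pyranone, then the benzo ring of unit 1 in the key step; unit 2 is carried in intact.

Key step: step 7

Remark: the target SMILES defines no configuration for the hindered C6–C8'' biaryl axis and there is no stereocenter, so the route is planned for the racemic mixture of atropisomers.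

**Route**

Step 1
Reactants: 1 3-(4-methoxyphenyl)propiolic acid; 2 di-tert-butyl 3-oxoglutarate (di-tert-butyl 3-oxopentanedioate)
Product: 5 tert-butyl 2-(2-tert-butoxy-2-oxoethyl)-6-(4-methoxyphenyl)-4-oxo-4H-pyran-3-carboxylate, via 3-(4-methoxyphenyl)propioloyl chloride 3 (not isolated), via di-tert-butyl 2-[3-(4-methoxyphenyl)propioloyl]-3-oxopentanedioate 4 (not isolated)
Conditions: 1, (COCl)2, DMF (cat.), CH2Cl2, 0 °C to rt, evaporate; then 2, MgCl2, pyridine, CH2Cl2, 0 °C to rt; Et3N (cat.), rt
Reagents that add atoms: none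
Why: C-acylation of the magnesium-chelated enolate of the symmetrical β-keto diester by the alkynoyl chloride, followed by 6-endo-dig oxa-Michael addition of the ketone enol oxygen to the ynone, is the classical alkynoyl chloride/β-keto ester route to 4-pyranone-3-carboxylates, and the symmetry of 2 leaves no regiochemical choice.

Step 2
Reactants: 5 tert-butyl 2-(2-tert-butoxy-2-oxoethyl)-6-(4-methoxyphenyl)-4-oxo-4H-pyran-3-carboxylate
Product: 7 2-(4-methoxyphenyl)-8H-pyrano[4,3-b]pyran-4,5,7-trione (cyclic anhydride in equilibrium with its 7-hydroxy enol), via 2-(carboxymethyl)-6-(4-methoxyphenyl)-4-oxo-4H-pyran-3-carboxylic acid 6 (not isolated)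
Conditions: CF3CO2H, CH2Cl2, rt, evaporate; then (CF3CO)2O, CH2Cl2, 0 °C to rt
Reagents that add atoms: none
Why: Acidolysis of both tert-butyl esters (loss of 2-methylpropene) and cyclodehydration of the 1,5-diacid with trifluoroacetic anhydride, as in the preparation of homophthalic anhydrides, should give the six-membered anhydride without heating the decarboxylation-prone pyranone-acetic acid.

Step 3
Reactants: 7 2-(4-methoxyphenyl)-8H-pyrano[4,3-b]pyran-4,5,7-trione
Product: 8 2-(2-isopropoxy-2-oxoethyl)-6-(4-methoxyphenyl)-4-oxo-4H-pyran-3-carboxylic acid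
Conditions: iPrOH (solvent), 80 °C
Reagents that add atoms: propan-2-ol, CC(C)O
Why: Alcoholysis of an unsymmetrical cyclic anhydride at its non-conjugated, more electrophilic carbonyl (C7), the selectivity known for homophthalic anhydride, should leave the vinylogous-carbonate-type C5 carboxyl as the free acid.

Step 4
Reactants: 8 2-(2-isopropoxy-2-oxoethyl)-6-(4-methoxyphenyl)-4-oxo-4H-pyran-3-carboxylic acid
Product: 10 7-isopropoxy-2-(4-methoxyphenyl)pyrano[4,3-b]pyran-4,5-dione, via isopropyl 2-[3-(chlorocarbonyl)-6-(4-methoxyphenyl)-4-oxo-4H-pyran-2-yl]acetate 9 (not isolated)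
Conditions: (COCl)2, DMF (cat.), CH2Cl2, 0 °C to rt; then Et3N, 0 °C; non-aqueous work-up, crystallization
Reagents that add atoms: none
Why: Enol lactonization, in which the acid chloride acylates the carbonyl oxygen of the enolized isopropyl ester in a six-membered closure (C-acylation would need a four-membered ring), is the closure by which homophthalic acid half esters give 3-alkoxyisocoumarins, and the amine removes the C8 proton before chloride can dealkylate the oxocarbenium ion.

Step 5
Reactants: 11 5,7,4'-trimethoxyflavone (5,7-dimethoxy-2-(4-methoxyphenyl)chromen-4-one)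
Product: 12 8-iodo-5,7-dimethoxy-2-(4-methoxyphenyl)chromen-4-one
Conditions: I2, CF3CO2Ag, CH2Cl2, rt, dark
Reagents that add atoms: iodine, II
Why: Electrophilic aromatic iodination of a 5,7-dimethoxyflavone should take place at C8, which is para to the 5-methoxy group, ortho to the 7-methoxy group and to O1, and less hindered than C6 between two methoxy groups (a free 5-OH would instead direct to C6).

Step 6
Reactants: 12 8-iodo-5,7-dimethoxy-2-(4-methoxyphenyl)chromen-4-one; 13 chloroacetaldehyde dimethyl acetal (2-chloro-1,1-dimethoxyethane)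
Product: 16 5,7-dimethoxy-8-(methoxyethynyl)-2-(4-methoxyphenyl)chromen-4-one, via lithium methoxyacetylide 14 (not isolated), via methoxyethynylzinc chloride 15 (not isolated)
Conditions: 13 (1.5 equiv), LiNEt2 (3 equiv per 13), THF, −78 to 0 °C; ZnCl2, 0 °C; then 12, Pd(PPh3)4 (5 mol %), THF, rt to 40 °C; NaHCO3 work-up, Et3N-deactivated silica
Reagents that add atoms: none
Why: Twofold elimination (methanol, then HCl) from the chloroacetal with the lithium amide gives the lithium alkoxyacetylide, and Negishi coupling of the derived alkynylzinc chloride with an aryl iodide under zerovalent palladium catalysis is an established route to aryl alkynyl ethers; the zinc reagent does not add to the flavone carbonyl.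

Step 7
Reactants: 10 7-isopropoxy-2-(4-methoxyphenyl)pyrano[4,3-b]pyran-4,5-dione; 16 5,7-dimethoxy-8-(methoxyethynyl)-2-(4-methoxyphenyl)chromen-4-one
Product: 18 7-isopropoxy-5-methoxy-2-(4-methoxyphenyl)-6-[5,7-dimethoxy-2-(4-methoxyphenyl)-4-oxo-4H-chromen-8-yl]chromen-4-one, via bridged lactone cycloadduct 17 (not isolated)
Conditions: 16 (1.3 equiv), Yb(fod)3 (10 mol %), 4 Å MS, toluene, 60 °C then 110 °C, sealed tube
Reagents that add atoms: none
Why: Proposed new method: the 2-pyranone ring of 10 (diene C4a=C8a–C8=C7) is electron-poor because C4a carries the C4 ketone, and more so when Yb(fod)3 (fod = 6,6,7,7,8,8,8-heptafluoro-2,2-dimethyloctane-3,5-dionate) binds the C4 and C5 carbonyl oxygens as a six-membered chelate, so it should add the electron-rich ynol ether 16 in an inverse-electron-demand [4+2] cycloaddition, after which the bridged lactone 17 expels C5 and O6 as CO2 by retro-[4+2] reaction. The closest known reaction type is the inverse-electron-demand Diels–Alder reaction of 3-acyl- and 3-alkoxycarbonyl-2-pyranones with ynamines, ketene acetals or vinyl ethers (thermal or lanthanide-catalysed) followed by loss of CO2, which has not been shown for an aryl ynol ether or for a 6-alkoxy-2-pyranone fused to a 4-pyranone. The one ring closed, the carbocycle C4a–C5–C6–C7–C8–C8a, forms by intermolecular [4+2] cycloaddition (new bonds C4a–C5 and C6–C7) and is aromatized by the cycloreversion, so the tetra-ortho-substituted C6–C8'' linkage is never made as a biaryl bond. No stereocenter survives: the two bridgehead centers of 17 vanish with CO2, and the biaryl axis, unspecified in the target, arises as a racemate. The selectivity needed is regiochemical, the aryl-bearing alkyne carbon (nucleophilic, β to the ether oxygen) bonding to C7 and the methoxy-bearing carbon to C4a; C7 is the vinylogous acceptor terminus of both the C4 and the C5 carbonyl and C4a their shared α-carbon, and the chelate reinforces this polarization, but the isopropoxy donor on C7 and a competing addition at C8a make this the open point of the route. Since O1 and C8–H already belong to the diene, this orientation is the only variable, and the wanted one puts the methoxy group on C5, the aryl group on C6 and the cleavable isopropoxy group on C7.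

Step 8
Reactants: 18 7-isopropoxy-5-methoxy-2-(4-methoxyphenyl)-6-[5,7-dimethoxy-2-(4-methoxyphenyl)-4-oxo-4H-chromen-8-yl]chromen-4-one
Product: 19 5,7-dihydroxy-6-[5-hydroxy-7-methoxy-2-(4-methoxyphenyl)-4-oxo-4H-chromen-8-yl]-2-(4-methoxyphenyl)chromen-4-one (target, CNP0146326.0)
Conditions: BCl3 (1 M in CH2Cl2, 8 equiv), CH2Cl2, −78 to 0 °C; then MeOH, aq. HCl
Reagents that add atoms: none
Why: Chemoselective Lewis acid ether cleavage: BCl3 removes aryl methyl ethers peri to a carbonyl through a six-membered boron chelate and secondary (isopropyl) aryl ethers by an SN1-like path, while the unchelated 7''-methoxy group and the two 4-methoxyphenyl ethers should be inert at or below 0 °C.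

**Compound list**
1 | 3-(4-methoxyphenyl)propiolic acid | COc1ccc(C#CC(=O)O)cc1 | starting material
2 | di-tert-butyl 3-oxoglutarate | CC(C)(C)OC(=O)CC(=O)CC(=O)OC(C)(C)C | starting material
3 | 3-(4-methoxyphenyl)propioloyl chloride (formed in the flask) | COc1ccc(C#CC(=O)Cl)cc1 | intermediate
4 | di-tert-butyl 2-[3-(4-methoxyphenyl)propioloyl]-3-oxopentanedioate (enolized, formed in the flask) | CC(C)(C)OC(=O)CC(=O)C(C(=O)C#Cc1ccc(OC)cc1)C(=O)OC(C)(C)C | intermediate
5 | tert-butyl 2-(2-tert-butoxy-2-oxoethyl)-6-(4-methoxyphenyl)-4-oxo-4H-pyran-3-carboxylate | CC(C)(C)OC(=O)CC1=C(C(=O)OC(C)(C)C)C(=O)C=C(O1)c1ccc(OC)cc1 | intermediate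
6 | 2-(carboxymethyl)-6-(4-methoxyphenyl)-4-oxo-4H-pyran-3-carboxylic acid (formed in the flask) | OC(=O)CC1=C(C(=O)O)C(=O)C=C(O1)c1ccc(OC)cc1 | intermediate
7 | 2-(4-methoxyphenyl)-8H-pyrano[4,3-b]pyran-4,5,7-trione | O=C1CC2=C(C(=O)O1)C(=O)C=C(O2)c1ccc(OC)cc1 | intermediate
8 | 2-(2-isopropoxy-2-oxoethyl)-6-(4-methoxyphenyl)-4-oxo-4H-pyran-3-carboxylic acid | CC(C)OC(=O)CC1=C(C(=O)O)C(=O)C=C(O1)c1ccc(OC)cc1 | intermediate
9 | isopropyl 2-[3-(chlorocarbonyl)-6-(4-methoxyphenyl)-4-oxo-4H-pyran-2-yl]acetate (formed in the flask) | CC(C)OC(=O)CC1=C(C(Cl)=O)C(=O)C=C(O1)c1ccc(OC)cc1 | intermediate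
10 | 7-isopropoxy-2-(4-methoxyphenyl)pyrano[4,3-b]pyran-4,5-dione | CC(C)Oc1cc2oc(-c3ccc(OC)cc3)cc(=O)c2c(=O)o1 | intermediate
11 | 5,7,4'-trimethoxyflavone | COc1ccc(cc1)-c1cc(=O)c2c(OC)cc(OC)cc2o1 | starting material
12 | 8-iodo-5,7-dimethoxy-2-(4-methoxyphenyl)chromen-4-one | COc1ccc(cc1)-c1cc(=O)c2c(OC)cc(OC)c(I)c2o1 | intermediate
13 | chloroacetaldehyde dimethyl acetal | COC(CCl)OC | starting material
14 | lithium methoxyacetylide (formed in the flask) | [Li]C#COC | intermediate
15 | methoxyethynylzinc chloride (formed in the flask) | COC#C[Zn]Cl | intermediate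
16 | 5,7-dimethoxy-8-(methoxyethynyl)-2-(4-methoxyphenyl)chromen-4-one | COC#Cc1c(OC)cc(OC)c2c(=O)cc(-c3ccc(OC)cc3)oc12 | intermediate
17 | bridged lactone cycloadduct: 2-oxabicyclo[2.2.2]octa-5,7-dien-3-one with bridgeheads C7 (isopropoxy) and C4a, etheno bridge C5(OMe)=C6(aryl) and bridge C8=C8a fused to the 4-pyranone; racemic, one enantiomer written; formed in the flask | CC(C)O[C@@]12OC(=O)[C@]3(C(OC)=C1c1c(OC)cc(OC)c4c(=O)cc(-c5ccc(OC)cc5)oc14)C(=O)C=C(c1ccc(OC)cc1)OC3=C2 | intermediate
18 | 7-isopropoxy-5-methoxy-2-(4-methoxyphenyl)-6-[5,7-dimethoxy-2-(4-methoxyphenyl)-4-oxo-4H-chromen-8-yl]chromen-4-one (racemic axis) | COc1c(-c2c(OC)cc(OC)c3c(=O)cc(-c4ccc(OC)cc4)oc23)c(OC(C)C)cc2oc(-c3ccc(OC)cc3)cc(=O)c12 | intermediate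
19 | 5,7-dihydroxy-6-[5-hydroxy-7-methoxy-2-(4-methoxyphenyl)-4-oxo-4H-chromen-8-yl]-2-(4-methoxyphenyl)chromen-4-one (racemic axis) | COc1ccc(-c2cc(=O)c3c(O)c(-c4c(OC)cc(O)c5c(=O)cc(-c6ccc(OC)cc6)oc45)c(O)cc3o2)cc1 | target

**Step count**
Total: 8 steps. Longest linear sequence: 6 steps (steps 1, 2, 3, 4, 7, 8); the dienophile branch (steps 5, 6) joins at step 7.

**Steps most likely to fail**

Risk 1, step 7 (key cycloaddition). The ynol ether may bond through its aryl-bearing carbon to C8a instead of C7, giving conjugate addition followed by [2+2] or hetero-[4+2] closure onto a carbonyl oxygen. It may also add in the reverse orientation, or hydrate or oligomerize faster than the hindered cycloaddition proceeds. The fallback uses known chemistry and replaces ring construction by biaryl cross-coupling; it sets out from 12 and returns at 18. Miyaura borylation of 12 (B2pin2, PdCl2(dppf), KOAc, dioxane, 90 °C) should give 5,7-dimethoxy-2-(4-methoxyphenyl)-8-(4,4,5,5-tetramethyl-1,3,2-dioxaborolan-2-yl)chromen-4-one F1. Purchased acacetin (5,7-dihydroxy-4'-methoxyflavone) would be alkylated at O7 (2-bromopropane, K2CO3, DMF; the chelated 5-OH is left) to 5-hydroxy-7-isopropoxy-2-(4-methoxyphenyl)chromen-4-one F2. Iodination at C6 under direction of the free 5-OH (BnMe3N·ICl2, CaCO3, CH2Cl2/MeOH) should give 5-hydroxy-6-iodo-7-isopropoxy-2-(4-methoxyphenyl)chromen-4-one F3. Methylation (Me2SO4, K2CO3, acetone, reflux) should give 6-iodo-7-isopropoxy-5-methoxy-2-(4-methoxyphenyl)chromen-4-one F4. Suzuki–Miyaura coupling of F1 with F4 (Pd2(dba)3, SPhos, K3PO4, toluene/H2O, 100 °C) should then give 18.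

Risk 2, step 6 (Negishi coupling to the ynol ether). Oxidative addition and transmetalation at the doubly ortho-substituted C8 iodide may be slow, so the alkoxyethynyl metal decomposes first, and the ynol ether may hydrate on work-up or chromatography. The fallback forms the alkyne by elimination instead of coupling; it sets out from 12 and returns at 16. Iodine–magnesium exchange of 12 (iPrMgCl·LiCl, THF, −40 °C) and acylation with N,2-dimethoxy-N-methylacetamide (Weinreb-type ketone synthesis) should give 5,7-dimethoxy-8-(methoxyacetyl)-2-(4-methoxyphenyl)chromen-4-one F5. Chelation-controlled enolization and O-triflation (LiN(SiMe3)2, PhNTf2, THF, −78 °C) should give (Z)-1-[5,7-dimethoxy-2-(4-methoxyphenyl)-4-oxochromen-8-yl]-2-methoxyvinyl trifluoromethanesulfonate F6. Anti elimination with KOtBu (THF, −78 °C) should then give 16.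

Risk 3, step 4 (enol lactonization). The cyclic dialkoxycarbenium intermediate may lose its isopropyl group to chloride, returning anhydride 7, and the acylal-like 6-alkoxy-2-pyranone may ring-open by hydrolysis during isolation. The fallback alkylates the anhydride enol on oxygen instead of cyclizing the half ester; it sets out from 7 and returns at 10. Treating 7 with Ag2CO3 and 2-iodopropane (toluene, rt, dark) should give 10 directly by silver-assisted O-alkylation of the ambident enol, the reaction type that converts glutaconic-type anhydrides into 6-alkoxy-2-pyranones. No new compound is formed.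

**Further compounds**
F1 | step 7 | 5,7-dimethoxy-2-(4-methoxyphenyl)-8-(4,4,5,5-tetramethyl-1,3,2-dioxaborolan-2-yl)chromen-4-one | COc1ccc(cc1)-c1cc(=O)c2c(OC)cc(OC)c(B3OC(C)(C)C(C)(C)O3)c2o1
F2 | step 7 | 5-hydroxy-7-isopropoxy-2-(4-methoxyphenyl)chromen-4-one | COc1ccc(cc1)-c1cc(=O)c2c(O)cc(OC(C)C)cc2o1
F3 | step 7 | 5-hydroxy-6-iodo-7-isopropoxy-2-(4-methoxyphenyl)chromen-4-one | COc1ccc(cc1)-c1cc(=O)c2c(O)c(I)c(OC(C)C)cc2o1
F4 | step 7 | 6-iodo-7-isopropoxy-5-methoxy-2-(4-methoxyphenyl)chromen-4-one | COc1ccc(cc1)-c1cc(=O)c2c(OC)c(I)c(OC(C)C)cc2o1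
F5 | step 6 | 5,7-dimethoxy-8-(methoxyacetyl)-2-(4-methoxyphenyl)chromen-4-one | COCC(=O)c1c(OC)cc(OC)c2c(=O)cc(-c3ccc(OC)cc3)oc12
F6 | step 6 | (Z)-1-[5,7-dimethoxy-2-(4-methoxyphenyl)-4-oxochromen-8-yl]-2-methoxyvinyl trifluoromethanesulfonate | CO/C=C(\OS(=O)(=O)C(F)(F)F)c1c(OC)cc(OC)c2c(=O)cc(-c3ccc(OC)cc3)oc12
F0 | step 4 | none | none
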